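## Retrosynthetic overview

1. The 1,2-dioxane (the only ring) is formed last from β-lactone 17: H2O2 opens the lactone at C3 (C3–O bond, inversion), then the new C3–OOH captures a C6 allyl cation (C6–O bond).
2. β-Lactone 17 comes from aldehyde 16 and ketene (C1–C2), with C3 set by the catalyst.
3. Aldehyde 16 comes from vinyl iodide 8 (C7–C14) and keto acetal 12 (C3–C6) by alkenyllithium addition (C6–C7 bond).
4. Vinyl iodide 8 comes from (E)-pent-2-enal by ethylation, Johnson–Claisen rearrangement (C10), alkyne formation and methylalumination (E C7=C8).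
5. Keto acetal 12 comes from ethyl vinyl ketone and acrolein diethyl acetal by cross-metathesis and copper-catalysed conjugate ethylation (C4).

Assumption: atom labels C1–C14 follow the acid chain of the target (C1 = carboxyl carbon, ring carbons C3–C6). Where a catalyst antipode is named, it is the one expected to give the stated configuration and would be confirmed on the first run.

## Route

Step 1
Reactants: 1 (2E)-pent-2-enal
Product: 2 (3R,4E)-hept-4-en-3-ol
Conditions: Et2Zn (1.5 equiv), (+)-MIB [(2R)-3-exo-morpholinoisoborneol, 4 mol%], hexane, 0 °C; aq. NH4Cl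
Reagents that add atoms: diethylzinc, CC[Zn]CC
Why: Amino-alcohol-catalysed enantioselective 1,2-addition of diethylzinc to an enal, in which the chiral zinc aminoalkoxide delivers ethyl to one carbonyl face and sets the carbinol centre as R.

Step 2
Reactants: 2 (3R,4E)-hept-4-en-3-ol
Product: 4 ethyl (3R,4E)-3-ethylhept-4-enoate, via ketene acetal 3 (not isolated)
Conditions: MeC(OEt)3 (5 equiv), EtCO2H (5 mol%), 140 °C, EtOH distilled off
Reagents that add atoms: triethyl orthoacetate, CC(OCC)(OCC)OCC
Why: Johnson–Claisen rearrangement through a chair transition state with the carbinol ethyl group equatorial, which transfers the R carbinol configuration suprafacially to the new C–C stereocentre (R, the future C10) and gives the E alkene.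

Step 3
Reactants: 4 ethyl (3R,4E)-3-ethylhept-4-enoate
Product: 6 (4R,5E)-4-ethyloct-5-en-1-yne, via aldehyde 5 (not isolated)
Conditions: i-Bu2AlH (1.1 equiv), CH2Cl2, −78 °C; then MeOH, K2CO3, dimethyl (1-diazo-2-oxopropyl)phosphonate, −78 °C → rt
Reagents that add atoms: dimethyl (1-diazo-2-oxopropyl)phosphonate, CC(=O)C(=[N+]=[N-])P(=O)(OC)OC
Why: One-pot half-reduction of the ester and Ohira–Bestmann (Seyferth–Gilbert) homologation of the aldehyde gives the terminal alkyne without touching the β-stereocentre.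

Step 4
Reactants: 6 (4R,5E)-4-ethyloct-5-en-1-yne
Product: 8 (1E,4R,5E)-4-ethyl-1-iodo-2-methylocta-1,5-diene, via alkenylalane 7 (not isolated)
Conditions: Me3Al (2 equiv), (C5H5)2ZrCl2 (20 mol%), CH2Cl2, 0 °C → rt; then I2, THF, −30 °C; aq. NaHCO3
Reagents that add atoms: trimethylaluminium, C[Al](C)C; iodine, II
Why: Negishi zirconium-catalysed methylalumination adds methyl and aluminium syn across the terminal alkyne with aluminium at the terminus, and iodinolysis with retention gives the E trisubstituted vinyl iodide.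

Step 5
Reactants: 9 pent-1-en-3-one; 10 3,3-diethoxyprop-1-ene
Product: 11 (4E)-6,6-diethoxyhex-4-en-3-one
Conditions: [1,3-bis(2,4,6-trimethylphenyl)imidazolidin-2-ylidene]dichloro(2-isopropoxybenzylidene)ruthenium (second-generation Hoveyda–Grubbs catalyst, 2 mol%), 9 (2 equiv), CH2Cl2, 40 °C
Reagents that add atoms: none
Why: Olefin cross-metathesis between an enone and an allylic acetal favours the E cross product and is driven by loss of ethene.

Step 6
Reactants: 11 (4E)-6,6-diethoxyhex-4-en-3-one
Product: 12 (5R)-6,6-diethoxy-5-ethylhexan-3-one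
Conditions: EtMgBr (1.2 equiv), CuBr·SMe2 (5 mol%), Josiphos-type ferrocenyl diphosphine (6 mol%, enantiomer giving 5R), t-BuOMe, −75 °C; aq. NH4Cl
Reagents that add atoms: ethylmagnesium bromide, CC[Mg]Br
Why: Copper-catalysed asymmetric conjugate addition of a Grignard reagent to an acyclic enone, in which the chiral diphosphine–copper complex adds ethyl to one face of the β-carbon and sets the future C4 as R.

Step 7
Reactants: 8 (1E,4R,5E)-4-ethyl-1-iodo-2-methylocta-1,5-diene; 12 (5R)-6,6-diethoxy-5-ethylhexan-3-one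
Product: 15 (2R,5E,8R,9E)-1,1-diethoxy-2,4,8-triethyl-4-methoxy-6-methyldodeca-5,9-diene (both epimers at the methoxy carbon), via alkenyllithium 13 (not isolated), via lithium alkoxide 14 (not isolated)
Conditions: t-BuLi (2.1 equiv), Et2O, −78 °C; add 12, −78 → −40 °C; then MeOTf (3 equiv), −78 → 0 °C
Reagents that add atoms: methyl trifluoromethanesulfonate, COS(=O)(=O)C(F)(F)F
Why: Lithium–iodine exchange with retention of alkene geometry, 1,2-addition of the alkenyllithium to the ketone and O-methylation of the alkoxide; the tertiary centre (future C6) forms without control, which is harmless because step 10 makes it planar again.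

Step 8
Reactants: 15 (2R,5E,8R,9E)-1,1-diethoxy-2,4,8-triethyl-4-methoxy-6-methyldodeca-5,9-diene
Product: 16 (2R,5E,8R,9E)-2,4,8-triethyl-4-methoxy-6-methyldodeca-5,9-dienal (both epimers at the methoxy carbon)
Conditions: PPTS (10 mol%), acetone/H2O (10:1), rt
Reagents that add atoms: water, O
Why: Mild acid-catalysed acetal hydrolysis frees the aldehyde, while the capped tertiary oxygen cannot form a lactol and the α-stereocentre is not epimerised under these conditions.

Step 9
Reactants: 16 (2R,5E,8R,9E)-2,4,8-triethyl-4-methoxy-6-methyldodeca-5,9-dienal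
Product: 17 (4S)-4-[(3R,6E,9R,10E)-5,9-diethyl-5-methoxy-7-methyltrideca-6,10-dien-3-yl]oxetan-2-one (both epimers at the methoxy carbon)
Conditions: AcCl (2 equiv), i-Pr2NEt (2.5 equiv), O-trimethylsilylquinidine (10 mol%), LiClO4 (1 equiv), CH2Cl2/Et2O, −78 °C
Reagents that add atoms: acetyl chloride, CC(Cl)=O
Why: Cinchona alkaloid/LiClO4-catalysed ketene–aldehyde [2+2] cycloaddition (Wynberg-type), in which the alkaloid-bound ketene enolate attacks one aldehyde face under catalyst control and sets the lactone carbon (future C3) as S.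

Step 10
Reactants: 17 (4S)-4-[(3R,6E,9R,10E)-5,9-diethyl-5-methoxy-7-methyltrideca-6,10-dien-3-yl]oxetan-2-one
Product: 19 2-[(3R,4R,6R)-4,6-diethyl-6-[(1E,4R,5E)-4-ethyl-2-methylocta-1,5-dien-1-yl]-1,2-dioxan-3-yl]acetic acid, via hydroperoxy acid 18 (not isolated)
Conditions: urea·H2O2 (5 equiv), DMF, 35 °C; aqueous wash and solvent switch to CH2Cl2 (crude, not purified); then confined chiral imidodiphosphorimidate Brønsted acid (BINOL-derived, N-triflyl, 5 mol%, enantiomer giving 6R), 5 Å MS, −40 °C
Reagents that add atoms: urea–hydrogen peroxide (source of hydrogen peroxide), NC(N)=O.OO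
Why: Proposed new method: in the first stage neutral H2O2 attacks the alkyl (C3) carbon of the β-lactone in an SN2 alkyl–oxygen cleavage, which inverts C3 to R and frees the carboxylic acid (closest known: neutral hydrolysis and alcoholysis of β-lactones and their opening at the β-carbon by thiolates, azide, halides and cuprates); in the second stage the strong chiral acid ionises the tertiary allylic methyl ether to an allyl cation paired with its chiral anion, and the tethered hydroperoxide closes the six-membered ring at C6 (attack at C8 would need an eight-membered ring) on the face selected by the anion, setting C6 as R from both ether epimers while the E alkene is kept (closest known: acid-catalysed formation of dialkyl peroxides from hydroperoxides and tertiary carbinols, and imidodiphosphorimidate-catalysed asymmetric hydroalkoxylation giving tertiary ethers).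

## Compound list

1 | (2E)-pent-2-enal | CC/C=C/C=O | starting material
2 | (3R,4E)-hept-4-en-3-ol | CC/C=C/[C@H](O)CC | intermediate
3 | (3R,4E)-3-[(1-ethoxyethenyl)oxy]hept-4-ene (ketene acetal) | CC/C=C/[C@H](OC(=C)OCC)CC | intermediate
4 | ethyl (3R,4E)-3-ethylhept-4-enoate | CC/C=C/[C@H](CC)CC(=O)OCC | intermediate
5 | (3R,4E)-3-ethylhept-4-enal | CC/C=C/[C@H](CC)CC=O | intermediate
6 | (4R,5E)-4-ethyloct-5-en-1-yne | CC/C=C/[C@H](CC)CC#C | intermediate
7 | [(1E,4R,5E)-4-ethyl-2-methylocta-1,5-dien-1-yl]dimethylalane | CC/C=C/[C@H](CC)C/C(C)=C/[Al](C)C | intermediate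
8 | (1E,4R,5E)-4-ethyl-1-iodo-2-methylocta-1,5-diene | CC/C=C/[C@H](CC)C/C(C)=C/I | intermediate
9 | pent-1-en-3-one (ethyl vinyl ketone) | CCC(=O)C=C | starting material
10 | 3,3-diethoxyprop-1-ene (acrolein diethyl acetal) | C=CC(OCC)OCC | starting material
11 | (4E)-6,6-diethoxyhex-4-en-3-one | CCC(=O)/C=C/C(OCC)OCC | intermediate
12 | (5R)-6,6-diethoxy-5-ethylhexan-3-one | CCC(=O)C[C@@H](CC)C(OCC)OCC | intermediate
13 | [(1E,4R,5E)-4-ethyl-2-methylocta-1,5-dien-1-yl]lithium | CC/C=C/[C@H](CC)C/C(C)=C/[Li] | intermediate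
14 | lithium (2R,5E,8R,9E)-1,1-diethoxy-2,4,8-triethyl-6-methyldodeca-5,9-dien-4-olate (both C4 epimers) | [Li+].CC/C=C/[C@H](CC)C/C(C)=C/C(CC)([O-])C[C@@H](CC)C(OCC)OCC | intermediate
15 | (2R,5E,8R,9E)-1,1-diethoxy-2,4,8-triethyl-4-methoxy-6-methyldodeca-5,9-diene (both C4 epimers) | CC/C=C/[C@H](CC)C/C(C)=C/C(CC)(OC)C[C@@H](CC)C(OCC)OCC | intermediate
16 | (2R,5E,8R,9E)-2,4,8-triethyl-4-methoxy-6-methyldodeca-5,9-dienal (both C4 epimers) | CC/C=C/[C@H](CC)C/C(C)=C/C(CC)(OC)C[C@@H](CC)C=O | intermediate
17 | (4S)-4-[(3R,6E,9R,10E)-5,9-diethyl-5-methoxy-7-methyltrideca-6,10-dien-3-yl]oxetan-2-one (both epimers at the methoxy carbon) | CC/C=C/[C@H](CC)C/C(C)=C/C(CC)(OC)C[C@@H](CC)[C@@H]1CC(=O)O1 | intermediate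
18 | (3R,4R,7E,10R,11E)-4,6,10-triethyl-3-hydroperoxy-6-methoxy-8-methyltetradeca-7,11-dienoic acid (both C6 epimers) | CC/C=C/[C@H](CC)C/C(C)=C/C(CC)(OC)C[C@@H](CC)[C@@H](CC(=O)O)OO | intermediate
19 | 2-[(3R,4R,6R)-4,6-diethyl-6-[(1E,4R,5E)-4-ethyl-2-methylocta-1,5-dien-1-yl]-1,2-dioxan-3-yl]acetic acid | CC/C=C/[C@H](CC)C/C(C)=C/[C@@]1(CC)C[C@@H](CC)[C@@H](CC(=O)O)OO1 | target

## Step count and risks

Total steps: 10 (each one-pot operation counted once). Longest linear sequence: 8 (steps 1–4, then 7–10). Steps 5–6 make the second fragment.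

The three steps most likely to fail:

**Step 10 (proposed new step).** The risks are acyl instead of alkyl attack by H2O2 (giving a peracid), a slow SN2 at the hindered C3, and a low C6 diastereomer ratio in the cation closure. The fallback uses the established closure of a tertiary hydroperoxide onto a secondary sulfonate. It sets out from 17 and comes back at 19. LiBH4 in THF reduces the lactone to the (3S)-1,3-diol F1. TBDPSCl/imidazole protects the primary hydroxyl to give the silyl ether F2, and MsCl/Et3N gives the secondary mesylate F3. 50% H2O2 with catalytic H2SO4 at 0 °C exchanges the tertiary allylic methyl ether for a hydroperoxide, giving the tertiary hydroperoxide F4 as both C6 epimers. KOt-Bu/18-crown-6 in THF closes the ring by SN2 at C3 with inversion, and after HPLC removal of the 6-epimer gives the dioxane silyl ether F5. Bu4NF gives the primary alcohol F6, and TEMPO/PhI(OAc)2 in MeCN/H2O oxidises it to 19. In this fallback C6 is not controlled and is resolved by separation.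

**Step 6.** The γ,γ-dialkoxy enone may give a low ee or competing 1,2-addition. The fallback sets out from 9 and comes back at 12, and delivers the vinyl group by rhodium catalysis in place of the ethyl group by copper. Cross-metathesis of 9 with (E)-hex-3-ene (same ruthenium catalyst) gives (4E)-hept-4-en-3-one F7. Asymmetric 1,4-addition of potassium vinyltrifluoroborate ([Rh(C8H12)2]BF4, BINAP enantiomer giving R, toluene/H2O, 100 °C) gives (5R)-5-ethylhept-6-en-3-one F8. Ozonolysis (O3, CH2Cl2, −78 °C; PPh3) gives (2R)-2-ethyl-4-oxohexanal F9, and HC(OEt)3/EtOH/PPTS acetalises only the aldehyde to give 12.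

**Step 7.** The ketone may enolise, and MeOTf may methylate the hindered alkoxide incompletely or attack the acetal. The fallback sets out from 6 and 12 and comes back at 15, and builds the trisubstituted alkene after the C6–C7 bond. n-BuLi deprotonates 6 and the lithium acetylide (with CeCl3, THF, −78 °C) adds to 12 to give the tertiary propargylic alcohol F10. NaAlH2(OCH2CH2OCH3)2 in THF followed by I2 gives the (Z)-iodo allylic alcohol F11 by hydroxyl-directed trans-hydroalumination. LiCu(CH3)2 in Et2O at 0 °C replaces iodine by methyl with retention to give the (E)-tertiary allylic alcohol F12, and KH/MeI in THF gives 15.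

## Further compounds

F1 | step 10 | (3S,4R,7E,10R,11E)-4,6,10-triethyl-6-methoxy-8-methyltetradeca-7,11-diene-1,3-diol (both C6 epimers) | CC/C=C/[C@H](CC)C/C(C)=C/C(CC)(OC)C[C@@H](CC)[C@@H](O)CCO
F2 | step 10 | (3S,4R,7E,10R,11E)-1-[(tert-butyldiphenylsilyl)oxy]-4,6,10-triethyl-6-methoxy-8-methyltetradeca-7,11-dien-3-ol (both C6 epimers) | CC/C=C/[C@H](CC)C/C(C)=C/C(CC)(OC)C[C@@H](CC)[C@@H](O)CCO[Si](c1ccccc1)(c1ccccc1)C(C)(C)C
F3 | step 10 | (3S,4R,7E,10R,11E)-1-[(tert-butyldiphenylsilyl)oxy]-4,6,10-triethyl-6-methoxy-8-methyltetradeca-7,11-dien-3-yl methanesulfonate (both C6 epimers) | CC/C=C/[C@H](CC)C/C(C)=C/C(CC)(OC)C[C@@H](CC)[C@@H](OS(C)(=O)=O)CCO[Si](c1ccccc1)(c1ccccc1)C(C)(C)C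
F4 | step 10 | (3S,4R,7E,10R,11E)-1-[(tert-butyldiphenylsilyl)oxy]-4,6,10-triethyl-6-hydroperoxy-8-methyltetradeca-7,11-dien-3-yl methanesulfonate (both C6 epimers) | CC/C=C/[C@H](CC)C/C(C)=C/C(CC)(OO)C[C@@H](CC)[C@@H](OS(C)(=O)=O)CCO[Si](c1ccccc1)(c1ccccc1)C(C)(C)C
F5 | step 10 | tert-butyl{2-[(3R,4R,6R)-4,6-diethyl-6-[(1E,4R,5E)-4-ethyl-2-methylocta-1,5-dien-1-yl]-1,2-dioxan-3-yl]ethoxy}diphenylsilane | CC/C=C/[C@H](CC)C/C(C)=C/[C@@]1(CC)C[C@@H](CC)[C@@H](CCO[Si](c2ccccc2)(c2ccccc2)C(C)(C)C)OO1
F6 | step 10 | 2-[(3R,4R,6R)-4,6-diethyl-6-[(1E,4R,5E)-4-ethyl-2-methylocta-1,5-dien-1-yl]-1,2-dioxan-3-yl]ethan-1-ol | CC/C=C/[C@H](CC)C/C(C)=C/[C@@]1(CC)C[C@@H](CC)[C@@H](CCO)OO1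
F7 | step 6 | (4E)-hept-4-en-3-one | CCC(=O)/C=C/CC
F8 | step 6 | (5R)-5-ethylhept-6-en-3-one | CCC(=O)C[C@@H](CC)C=C
F9 | step 6 | (2R)-2-ethyl-4-oxohexanal | CCC(=O)C[C@@H](CC)C=O
F10 | step 7 | (2R,8R,9E)-1,1-diethoxy-2,4,8-triethyldodec-9-en-5-yn-4-ol (both C4 epimers) | CC/C=C/[C@H](CC)CC#CC(CC)(O)C[C@@H](CC)C(OCC)OCC
F11 | step 7 | (2R,5Z,8R,9E)-1,1-diethoxy-2,4,8-triethyl-6-iodododeca-5,9-dien-4-ol (both C4 epimers) | CC/C=C/[C@H](CC)C/C(I)=C/C(CC)(O)C[C@@H](CC)C(OCC)OCC
F12 | step 7 | (2R,5E,8R,9E)-1,1-diethoxy-2,4,8-triethyl-6-methyldodeca-5,9-dien-4-ol (both C4 epimers) | CC/C=C/[C@H](CC)C/C(C)=C/C(CC)(O)C[C@@H](CC)C(OCC)OCC
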